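The dihydropyranone ring O1–C2–C3–C4–C4a–C8a is assembled late by a formal (3+3) annulation in which dibenzyl malonate acts as a C,O-1,3-dinucleophile. Two features are exploited: the oxygen of the 4-hydroxyphenyl ring (ring D) is para to C4, so C4 can be made the electrophilic carbon of a para-quinone methide, and C8a, the ring A carbon ortho to C4a, can carry a bromide. In one flask an enantioselective 1,6-addition forms C3–C4 and sets C4, and copper-catalysed enolate O-arylation forms O1–C8a. The precursor is a racemic silyl-protected benzhydryl acetate that already carries the 4-methoxy-2-pyranone.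

Key step: step 5

Remark: locants O1, C2, C3, C4, C4a, C5–C8 and C8a are those of the chroman-2-one core of the target, ring A is its benzo ring and ring D the 4-hydroxyphenyl group; CIP analysis of the target SMILES gives 4R.

Step 1
Reactants: 1 4-bromo-2-fluoro-6-methylbenzoic acid
Product: 2 2-(benzyloxy)-4-bromo-6-methylbenzoic acid
Conditions: BnOH (3 equiv), KOt-Bu (3.2 equiv), DMSO, 100 °C; then 1 M HCl
Reagents that add atoms: benzyl alcohol, OCc1ccccc1
Why: Nucleophilic aromatic substitution (SNAr) in which benzyl oxide displaces the fluoride ortho to the carboxylate, C–F being far more labile than C–Br towards addition–elimination; no stereocentre is formed.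

Step 2
Reactants: 2 2-(benzyloxy)-4-bromo-6-methylbenzoic acid
Product: 3 6-(benzyloxy)-4-bromo-3-iodo-2-methylbenzoic acid
Conditions: NIS (1.1 equiv), TFA (cat.), MeCN, 0 °C → rt
Reagents that add atoms: N-iodosuccinimide, O=C1CCC(=O)N1I
Why: Electrophilic aromatic iodination should go para to the benzyloxy group, at the position also ortho to methyl (the later C4a), which gives the I/Br pair needed for a chemoselective metalation; no stereocentre is formed.

Step 3
Reactants: 3 6-(benzyloxy)-4-bromo-3-iodo-2-methylbenzoic acid; 4 methyl (2E)-3-methoxybut-2-enoate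
Product: 8 6-[6-(benzyloxy)-4-bromo-3-iodo-2-methylphenyl]-4-methoxy-2H-pyran-2-one, via acid chloride 5 (not isolated), via lithium dienolate 6 (not isolated), via keto ester 7 (not isolated)
Conditions: (COCl)2, DMF (cat.), CH2Cl2, 0 °C → rt, concentrate; 4 (2.1 equiv), LDA (2.0 equiv), THF, −78 °C, then 5, −78 °C → 50 °C; aq. NH4Cl
Reagents that add atoms: none
Why: Vinylogous Claisen γ-acylation of the lithium dienolate by the aroyl chloride, followed by lactonisation of the ketone enolate oxygen onto the ester that the E-enol ether holds cis to the new CH2, should build the 4-methoxy-2-pyranone in one step; free amide base is avoided so that the aryl halides are not metalated, and no stereocentre is formed.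

Step 4
Reactants: 8 6-[6-(benzyloxy)-4-bromo-3-iodo-2-methylphenyl]-4-methoxy-2H-pyran-2-one; 9 4-[(tert-butyldimethylsilyl)oxy]benzaldehyde
Product: 12 [4-(benzyloxy)-6-bromo-3-(4-methoxy-2-oxo-2H-pyran-6-yl)-2-methylphenyl]{4-[(tert-butyldimethylsilyl)oxy]phenyl}methyl acetate (racemic), via arylmagnesium chloride 10 (not isolated), via magnesium alkoxide 11 (not isolated)
Conditions: i-PrMgCl·LiCl (1.05 equiv), THF, −40 °C; 9, −40 → 0 °C; Ac2O, DMAP (cat.), 0 °C → rt
Reagents that add atoms: acetic anhydride, CC(=O)OC(C)=O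
Why: Iodine–magnesium exchange with the turbo-Grignard reagent is selective for C–I over C–Br and should outrun addition to the pyranone at −40 °C, the aryl Grignard adds to the aldehyde and the alkoxide is acetylated in the flask; the carbinol centre is left racemic because it becomes planar in step 5.

Step 5
Reactants: 12 [4-(benzyloxy)-6-bromo-3-(4-methoxy-2-oxo-2H-pyran-6-yl)-2-methylphenyl]{4-[(tert-butyldimethylsilyl)oxy]phenyl}methyl acetate; 13 dibenzyl malonate
Product: 17 benzyl (4R)-7-(benzyloxy)-4-(4-hydroxyphenyl)-6-(4-methoxy-2-oxo-2H-pyran-6-yl)-5-methyl-2-oxo-3,4-dihydro-2H-chromene-3-carboxylate (C3 epimers), via quinone methide 14 (not isolated), via malonate adduct 15 (not isolated), via ketene acetal 16 (not isolated)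
Conditions: 13 (1.1 equiv), cinchona-derived N-benzylammonium bromide with free C9–OH (10 mol %), CsF (1.5 equiv), Cs2CO3 (3 equiv), toluene, −20 °C → rt; then CuI (10 mol %), N,N′-dimethylethylenediamine (20 mol %), THF, 65 °C, 0.02 M; then 1 M HCl, THF, rt
Reagents that add atoms: water, O
Why: Fluoride removes the silyl group of 12 and the phenoxide expels acetate to give quinone methide 14, the chiral ammonium enolate of 13 adds 1,6 to its exocyclic carbon (C3–C4 bond), and the copper(I) enolate of adduct 15 then undergoes oxidative addition at the ortho C–Br bond and C–O reductive elimination (O1–C8a bond) to ketene acetal 16, which aqueous acid hydrolyses to lactone 17. The closest known reaction types are the phase-transfer-catalysed enantioselective 1,6-addition of malonates to para-quinone methides and the copper(I)-catalysed domino C-benzylation/intramolecular enolate O-arylation of 1,3-dicarbonyl compounds with 2-bromobenzyl electrophiles that gives 4H-chromenes. The one ring closed is the six-membered O1–C2–C3–C4–C4a–C8a ring, by intramolecular Ullmann-type C(aryl)–O coupling in which the enolate oxygen attacks the aryl–copper carbon in a 6-exo sense, C-arylation being excluded because it would need a four-membered ring. C4 is set in the 1,6-addition by the cinchona ammonium ion pair, which shields one face of the planar methide, and the pseudoenantiomeric catalyst series is chosen so that 4R results, while C3 stays epimerisable and is removed in step 6. The step needs ring closure to be faster than intermolecular aryl ether formation by the ring D phenoxide and than retro-1,6-addition, which the bromine placed ortho to C4a, the high dilution and the mild coupling temperature should secure.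

Step 6
Reactants: 17 benzyl (4R)-7-(benzyloxy)-4-(4-hydroxyphenyl)-6-(4-methoxy-2-oxo-2H-pyran-6-yl)-5-methyl-2-oxo-3,4-dihydro-2H-chromene-3-carboxylate
Product: 19 (4R)-7-hydroxy-4-(4-hydroxyphenyl)-6-(4-methoxy-2-oxo-2H-pyran-6-yl)-5-methyl-3,4-dihydro-2H-chromen-2-one, via carboxylic acid 18 (not isolated)
Conditions: H2 (1 atm), 10% Pd/C, EtOAc–THF, rt; filter; 1,4-dioxane, 90 °C
Reagents that add atoms: none
Why: Catalytic hydrogenolysis removes the benzyl ether and the benzyl ester, and the resulting 2-oxochroman-3-carboxylic acid (a malonic half ester) should decarboxylate on warming, which turns C3 into CH2 without touching the C4 stereocentre.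

Compound list
1 | 4-bromo-2-fluoro-6-methylbenzoic acid | Cc1cc(Br)cc(F)c1C(=O)O | starting material
2 | 2-(benzyloxy)-4-bromo-6-methylbenzoic acid | Cc1cc(Br)cc(OCc2ccccc2)c1C(=O)O | intermediate
3 | 6-(benzyloxy)-4-bromo-3-iodo-2-methylbenzoic acid | Cc1c(I)c(Br)cc(OCc2ccccc2)c1C(=O)O | intermediate
4 | methyl (2E)-3-methoxybut-2-enoate | COC(=O)/C=C(/OC)C | starting material
5 | 6-(benzyloxy)-4-bromo-3-iodo-2-methylbenzoyl chloride | Cc1c(I)c(Br)cc(OCc2ccccc2)c1C(Cl)=O | intermediate
6 | lithium dienolate of 4 (lithium 1,3-dimethoxybuta-1,3-dien-1-olate) | [Li]OC(OC)=CC(=C)OC | intermediate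
7 | methyl (2E)-5-[6-(benzyloxy)-4-bromo-3-iodo-2-methylphenyl]-3-methoxy-5-oxopent-2-enoate | COC(=O)/C=C(/OC)CC(=O)c1c(C)c(I)c(Br)cc1OCc1ccccc1 | intermediate
8 | 6-[6-(benzyloxy)-4-bromo-3-iodo-2-methylphenyl]-4-methoxy-2H-pyran-2-one | COc1cc(-c2c(C)c(I)c(Br)cc2OCc2ccccc2)oc(=O)c1 | intermediate
9 | 4-[(tert-butyldimethylsilyl)oxy]benzaldehyde | O=Cc1ccc(O[Si](C)(C)C(C)(C)C)cc1 | starting material
10 | [4-(benzyloxy)-6-bromo-3-(4-methoxy-2-oxo-2H-pyran-6-yl)-2-methylphenyl]magnesium chloride | COc1cc(-c2c(C)c([Mg]Cl)c(Br)cc2OCc2ccccc2)oc(=O)c1 | intermediate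
11 | chloromagnesium alkoxide of [4-(benzyloxy)-6-bromo-3-(4-methoxy-2-oxo-2H-pyran-6-yl)-2-methylphenyl]{4-[(tert-butyldimethylsilyl)oxy]phenyl}methanol (racemic) | COc1cc(-c2c(C)c(C(O[Mg]Cl)c3ccc(O[Si](C)(C)C(C)(C)C)cc3)c(Br)cc2OCc2ccccc2)oc(=O)c1 | intermediate
12 | [4-(benzyloxy)-6-bromo-3-(4-methoxy-2-oxo-2H-pyran-6-yl)-2-methylphenyl]{4-[(tert-butyldimethylsilyl)oxy]phenyl}methyl acetate (racemic) | COc1cc(-c2c(C)c(C(OC(C)=O)c3ccc(O[Si](C)(C)C(C)(C)C)cc3)c(Br)cc2OCc2ccccc2)oc(=O)c1 | intermediate
13 | dibenzyl malonate (dibenzyl propanedioate) | O=C(CC(=O)OCc1ccccc1)OCc1ccccc1 | starting material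
14 | 6-{6-(benzyloxy)-4-bromo-2-methyl-3-[(4-oxocyclohexa-2,5-dien-1-ylidene)methyl]phenyl}-4-methoxy-2H-pyran-2-one | COc1cc(-c2c(C)c(C=C3C=CC(=O)C=C3)c(Br)cc2OCc2ccccc2)oc(=O)c1 | intermediate
15 | dibenzyl 2-[(R)-[4-(benzyloxy)-6-bromo-3-(4-methoxy-2-oxo-2H-pyran-6-yl)-2-methylphenyl](4-hydroxyphenyl)methyl]propanedioate | COc1cc(-c2c(OCc3ccccc3)cc(Br)c(c2C)[C@@H](c2ccc(O)cc2)C(C(=O)OCc2ccccc2)C(=O)OCc2ccccc2)oc(=O)c1 | intermediate
16 | benzyl (4R)-2,7-bis(benzyloxy)-4-(4-hydroxyphenyl)-6-(4-methoxy-2-oxo-2H-pyran-6-yl)-5-methyl-4H-chromene-3-carboxylate | COc1cc(-c2c(OCc3ccccc3)cc3c(c2C)[C@@H](c2ccc(O)cc2)C(C(=O)OCc2ccccc2)=C(OCc2ccccc2)O3)oc(=O)c1 | intermediate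
17 | benzyl (4R)-7-(benzyloxy)-4-(4-hydroxyphenyl)-6-(4-methoxy-2-oxo-2H-pyran-6-yl)-5-methyl-2-oxo-3,4-dihydro-2H-chromene-3-carboxylate (C3 epimers) | COc1cc(-c2c(OCc3ccccc3)cc3c(c2C)[C@@H](c2ccc(O)cc2)C(C(=O)OCc2ccccc2)C(=O)O3)oc(=O)c1 | intermediate
18 | (4R)-7-hydroxy-4-(4-hydroxyphenyl)-6-(4-methoxy-2-oxo-2H-pyran-6-yl)-5-methyl-2-oxo-3,4-dihydro-2H-chromene-3-carboxylic acid (C3 epimers) | COc1cc(-c2c(O)cc3c(c2C)[C@@H](c2ccc(O)cc2)C(C(=O)O)C(=O)O3)oc(=O)c1 | intermediate
19 | (4R)-7-hydroxy-4-(4-hydroxyphenyl)-6-(4-methoxy-2-oxo-2H-pyran-6-yl)-5-methyl-3,4-dihydro-2H-chromen-2-one (CNP0207475.1) | COc1cc(-c2c(O)cc3c(c2C)[C@@H](c2ccc(O)cc2)CC(=O)O3)oc(=O)c1 | target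

Total step count: 6. Longest linear sequence: 6 steps (1 → 19).

Steps most likely to fail

1. Step 5. Ring closure through the ester-enolate oxygen may be slower than reduction of the C–Br bond, than intermolecular aryl ether formation by the free ring D phenoxide, or than retro-1,6-addition, which would erode the configuration at C4. The fallback sets out again from 12. Meldrum's acid (2,2-dimethyl-1,3-dioxane-4,6-dione) replaces 13 as a cyclic C,O-donor under the same fluoride/chiral ammonium regime and should give the Meldrum's acid adduct F1. Its cyclic 1,3-dicarbonyl enolate is of the type whose oxygen is arylated in the known copper-catalysed chromene synthesis, so CuI/diamine in the same flask should give the fused aryloxy-dioxinone F2. On warming with water F2 should lose acetone (acylketene), hydrate and decarboxylate to the 7-O-benzyl lactone F3. Hydrogenolysis of F3 (H2, Pd/C) rejoins the route at 19.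

2. Step 3. The dienolate may be acylated at oxygen or at its α-carbon instead of the γ-carbon, and acyl transfer from the doubly ortho-substituted aroyl chloride may be slow, so that acid 3 is recovered or O-acyl products form. The fallback sets out from 3 through acid chloride 5. A Lewis-acid-promoted vinylogous Mukaiyama acylation (ZnCl2, CH2Cl2) with 2,2-dimethyl-6-methylene-4-(trimethylsilyloxy)-4H-1,3-dioxine, which reacts through the acylium-like chloride, should give the β-keto dioxinone F4. Thermolysis in toluene (110 °C) releases acetone, and the acylketene should close to the 4-hydroxy-2-pyranone F5. O-Methylation of F5 (Me2SO4, K2CO3, acetone) comes back to the route at 8.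

3. Step 1. The carboxylate formed under the basic conditions may deactivate the ring so far that fluoride displacement stalls, or needs temperatures at which the bromide is also attacked. The fallback sets out from 1. Esterification with tert-butyl 2,2,2-trichloroacetimidate (cat. BF3·OEt2) should give the tert-butyl ester F6, whose non-ionisable ester activates the ortho-fluoride and resists transesterification. SNAr with sodium benzyl oxide (NaH, BnOH, DMF, 50 °C) should then give the benzyl ether F7, and TFA in CH2Cl2 cleaves the tert-butyl ester and comes back to the route at 2.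

Further compounds
F1 | step 5 | 5-[(R)-[4-(benzyloxy)-6-bromo-3-(4-methoxy-2-oxo-2H-pyran-6-yl)-2-methylphenyl](4-hydroxyphenyl)methyl]-2,2-dimethyl-1,3-dioxane-4,6-dione | COc1cc(-c2c(OCc3ccccc3)cc(Br)c(c2C)[C@@H](c2ccc(O)cc2)C2C(=O)OC(C)(C)OC2=O)oc(=O)c1
F2 | step 5 | (5R)-8-(benzyloxy)-5-(4-hydroxyphenyl)-7-(4-methoxy-2-oxo-2H-pyran-6-yl)-2,2,6-trimethyl-4H,5H-[1,3]dioxino[4,5-b]chromen-4-one (O-arylated Meldrum's acid adduct) | COc1cc(-c2c(OCc3ccccc3)cc3c(c2C)[C@@H](c2ccc(O)cc2)C2=C(O3)OC(C)(C)OC2=O)oc(=O)c1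
F3 | step 5 | (4R)-7-(benzyloxy)-4-(4-hydroxyphenyl)-6-(4-methoxy-2-oxo-2H-pyran-6-yl)-5-methyl-3,4-dihydro-2H-chromen-2-one | COc1cc(-c2c(OCc3ccccc3)cc3c(c2C)[C@@H](c2ccc(O)cc2)CC(=O)O3)oc(=O)c1
F4 | step 3 | 6-{2-[6-(benzyloxy)-4-bromo-3-iodo-2-methylphenyl]-2-oxoethyl}-2,2-dimethyl-4H-1,3-dioxin-4-one | Cc1c(I)c(Br)cc(OCc2ccccc2)c1C(=O)CC1=CC(=O)OC(C)(C)O1
F5 | step 3 | 6-[6-(benzyloxy)-4-bromo-3-iodo-2-methylphenyl]-4-hydroxy-2H-pyran-2-one | Oc1cc(-c2c(C)c(I)c(Br)cc2OCc2ccccc2)oc(=O)c1
F6 | step 1 | tert-butyl 4-bromo-2-fluoro-6-methylbenzoate | Cc1cc(Br)cc(F)c1C(=O)OC(C)(C)C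
F7 | step 1 | tert-butyl 2-(benzyloxy)-4-bromo-6-methylbenzoate | Cc1cc(Br)cc(OCc2ccccc2)c1C(=O)OC(C)(C)C
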